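**Remarks on the chemistry.** Assumption: in the reversible oxa-Michael closure the 2,4-trans chroman is the more stable C2 epimer, because the doubly ortho-substituted ring D is taken to sit pseudo-axial on C4 (away from the peri hydrogen H5) with the C2 side chain equatorial. Structure check: 13 and 16 are both (2R,4S) and carry the connectivity of the target; in lactol 11 the hemiacetal carbon is C2, and the centre created in the Friedel–Crafts step is C4. Design of 13: it keeps four benzyl ethers (one neutral hydrogenolysis is the only deprotection the target tolerates), is used as the purified trans diastereomer, and is annulated with the same amine that closes ring C.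

## Structural features

The target is a 2,4-trans-4-arylflavan: a chroman (aromatic ring A fused to the pyran ring C) with a free 7-hydroxyl, a 4-hydroxyphenyl group (ring B) on C2, and a 2,4,6-trihydroxy-3-dodecanoylphenyl group (ring D) on C4 through the C4–C1' bond. The only stereocentres are C2 (R) and C4 (S); they are 1,3-related across the C3 methylene and their aryl groups lie on opposite faces of ring C. Ring D is a C-acylated phloroglucinol whose two free ring carbons are equivalent before it is joined to C4, so the position of the dodecanoyl group poses no regiochemical problem, but its two ortho oxygens make C4 a crowded diarylmethine. The fragile element is the O1–C2 bond, a benzylic ether para to the ring B oxygen: acid opens it to a para-quinone methide and C2 loses its configuration. The free acylphloroglucinol is in addition air- and base-sensitive and carries an enolisable aryl ketone. The real difficulty is therefore absolute control at the hindered C4, the trans placement of C2, and survival of O1–C2 through every step after it has become benzylic. The key step exploits the fact that the six carbons of ring B (C1'' to C6'', oxygen on C4'' para to the C2–C1'' bond) map onto a C2-bound acetaldehyde unit (C1'', C2'') plus a four-carbon enone (C3'' to C6''). While C2 carries that sp3 chain, or the cyclohexenone made from it, O1–C2 is an ordinary alkyl aryl ether and cannot ionise.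

## Logic of the disconnections

20 ⇒ 19. The four O–CH2Ph bonds (O7 and the three ring D oxygens) are cut. 20 tolerates neither acid nor strong base, so all phenols must be freed together under neutral conditions. The gain is that every earlier intermediate is a non-chelating, oxidation-stable ether. The forward step must spare O1–C2 and the aryl ketone.

19 ⇒ 16 (through 17 and 18). No skeletal bond is cut; ring B is taken back from the phenol to the cyclohex-2-enone oxidation level. This confines the benzylic, ionisable form of O1–C2 to the last two steps and turns ring B into an annulation retron. The forward step must dehydrogenate under near-neutral conditions, with enolisation away from C1'' and in the presence of a second ketone.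

16 ⇒ 13 + 14. C1''–C6'' and C2''–C3'' are cut, the two bonds of a Robinson-type annulation. One ring and four carbons are removed, leaving a chroman with a two-carbon aldehyde on C2. The demand is that carbon–carbon bond formation at C1'' must outrun opening of ring C, since 13 is a β-aryloxy aldehyde.

13 ⇒ 12. O1–C2 is cut (retro-oxa-Michael). A β-aryloxy aldehyde is the adduct of a phenol and an enal, and because that addition is reversible C2 can be set relative to C4 under equilibrium conditions. Ring C and one stereocentre disappear. The forward step requires the trans epimer to be favoured.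

12 ⇒ 11 + 7. The alkene between the former hemiacetal carbon and the ylide carbon is cut. Two carbons are removed and the enal returns to a lactol. The forward step needs 11 to react through its ring-opened tautomer 10 and to take up only one unit of 7.

11 ⇒ 8 + 9. C4–C4a is cut, and with it the hemiacetal O–C2 bond. C4 is β to the aldehyde carbon and ortho to the ring A oxygen, the pattern of a conjugate Friedel–Crafts addition followed by hemiacetal closure. The molecule falls into two halves of similar size, and the only lasting stereocentre made by a chiral catalyst is created here. The forward step needs attack through C6 of 9 (ortho to OH) and face control at a hindered β-carbon.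

8 ⇒ 6 + 7. The Cα=Cβ bond of the enal is cut. This reduces the ring D piece to a benzaldehyde and reuses 7. The demand is single olefination of a hindered aldehyde.

6 ⇒ 5. Three O–CH2Ph bonds are cut. Protection is placed after both carbonyl groups are on the ring, so that no Lewis acid is used on a benzyl ether. The demand is O- rather than C-alkylation of three chelated hydroxyls.

5 ⇒ 3. The ring–CHO bond is cut. The two free ring carbons of 3 are equivalent, so formylation fixes the 1,3-relation of the two carbonyl groups without a regiochemical choice. The demand is mono-formylation of the ring rather than reaction at the ketone.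

3 ⇒ 1 + 2. The ring–acyl bond is cut, giving two commercial materials. The demand is mono-C-acylation.

## Other disconnections considered

Alternative 1: The cut removes ring D. C1'–C6', C2'–C3' and C5'–C6' are broken, leaving a 2,4-disubstituted chroman with a silyloxy-alkyne on C4, A1, and the four-carbon partner 3-(benzyloxy)cyclobut-2-en-1-one, A2.
- Forward step: heating opens A2 to a vinylketene, which adds across the alkyne of A1 in a [2+2] sense. The new four-membered ring opens again, the resulting triene closes by 6π-electrocyclisation and tautomerises to phenol A3, with the three ring D oxygens distinguished as OH, OSi(iPr)3 and OBn (a Danheiser benzannulation).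
- In its favour: the cascade is thermal and neutral. The crowded C4–C1' bond is never made by substitution at C4. Ring D regiochemistry is fixed by the polarity of the ynol ether, and ring A arrives with the chroman and needs no regiocontrol. On these regiochemical points it is the equal or the better of the chosen plan.
- Against it here: ring B with its oxygen is present from the start, so the ionisable O1–C2 bond must survive alkyne installation, the benzannulation at about 80–110 °C and, above all, late C-acylation of ring D, which needs Lewis-acid conditions or a Fries shift. The differentiation of the ring D oxygens is not needed, because C3' and C5' become equivalent on deprotection. C4 must first be set trans to C2 with a two-carbon alkyne precursor.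
- Comparison: in step count it is no shorter (chroman core, alkyne, annulation, acylation, two deprotections). Its weak point, acid chemistry after the benzylic ether exists, is exactly what the chosen plan avoids.

Alternative 2: The cut is in ring A, at C4a–C5 and C8–C8a. It returns the open-chain malonate A4 (C4a as the malonate carbon, C4 and C2 already configured, C2 as a silyl ether) and enone 14.
- Forward step: base-mediated Michael addition of A4 to 14, then Claisen-type closure of the methyl ketone on one ester, gives the cyclohexane-1,3-dione ester A5. Loss of the ester, desilylation, condensation of the C2 hydroxyl with the C8a carbonyl (closing ring C with retention at C2) and dehydrogenation would then give the 7-hydroxychroman.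
- In its favour: the Michael–Claisen route to 1,3-diones is dependable. Ring A is built with unambiguous regiochemistry, with no ortho/para question as in step 5 of the chosen route; on this point the alternative is better. O1–C2 forms without touching the configuration of C2, and no β-aryloxy aldehyde with its retro-oxa-Michael liability appears.
- Against it here: the donor is a malonate carbon next to the C4 methine with its doubly ortho-substituted ring D, so the quaternary C4a centre is formed in a very crowded place. Both stereocentres must be set in an open chain beforehand. Oxidising a cyclohexane-1,3-dione derivative to a resorcinol needs forcing dehydrogenation at a stage where the 4-benzyloxybenzylic O1–C2 ether already exists.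
- Comparison: it uses the same enone 14 and the same idea of aromatising a carbocycle late, but on ring A, where this does not postpone the labile ether. It is the longest of the four plans.

Alternative 3: The cut takes O1–C2 and C4–C4a together, so that ring C comes from the trans-diarylcyclopropane A6 and phenol 9.
- Forward step: anodic oxidation of A6 to its radical cation; opening of the three-membered ring by the phenol oxygen at C2 with inversion; a second electron transfer to the ring D-stabilised C4 cation; and capture of that cation by C6 of the new aryl ether, giving the bromo-flavan A7. Bromine–lithium exchange and acylation would then bring in the dodecanoyl group before hydrogenolysis.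
- In its favour: it is the most convergent plan. Both ring C bonds form in one operation from two simple pieces, C2 is set stereospecifically from a cyclopropane accessible by asymmetric cyclopropanation, and the electron-rich ring D is put to use. In step economy it is better than the chosen plan (about eight steps against eleven).
- Against it here: three easily oxidised arenes compete at the anode (ring D, phenol 9, and the product A7, itself a 4-alkoxybenzylic ether), so over-oxidation and ionisation of O1–C2 in the acidified anolyte are likely. The phenol must react first through oxygen and then through the correct carbon. C4 depends only on the diastereoselectivity of a cation cyclisation. A two-bond oxy-arylation with a phenol as both nucleophiles lacks a close model, whereas every step of the chosen route is a known reaction type.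
- Comparison: both routes end with hydrogenolysis. The alternative carries the benzylic ether through an electrolysis and an organolithium step; the chosen plan carries it through two near-neutral steps only.

Key step: step 8

## Route

Step 1
Reactants: 1 phloroglucinol; 2 dodecanoyl (lauroyl) chloride
Product: 3 1-(2,4,6-trihydroxyphenyl)dodecan-1-one
Conditions: AlCl3 (3.5 equiv), CH2Cl2/MeNO2, 0 °C to 40 °C; then ice, aq. HCl
Reagents that add atoms: none
Why: Friedel–Crafts acylation; the three ring carbons of 1 are equivalent and the aluminium chelate of the first ketone deactivates the ring, so mono-C-acylation should dominate and any O-ester should rearrange under the conditions.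

Step 2
Reactants: 3 1-(2,4,6-trihydroxyphenyl)dodecan-1-one
Product: 5 3-dodecanoyl-2,4,6-trihydroxybenzaldehyde, via iminium chloride 4 (not isolated)
Conditions: POCl3 (1.2 equiv), DMF (1.5 equiv), EtOAc, 0 °C to rt; then H2O, 50 °C
Reagents that add atoms: N,N-dimethylformamide, CN(C)C=O; water, O
Why: Vilsmeier–Haack formylation, a known reaction of acylphloroglucinols; the two free ring carbons of 3 are equivalent, the ring rather than the chelated ketone is the nucleophile at low temperature, and iminium salt 4 is deactivated towards a second attack until water releases the aldehyde.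

Step 3
Reactants: 5 3-dodecanoyl-2,4,6-trihydroxybenzaldehyde
Product: 6 2,4,6-tris(benzyloxy)-3-dodecanoylbenzaldehyde
Conditions: BnBr (3.6 equiv), K2CO3 (4.5 equiv), DMF, 60 °C
Reagents that add atoms: benzyl bromide, BrCc1ccccc1
Why: Williamson ether synthesis; in a dipolar aprotic solvent the potassium phenoxides alkylate on oxygen, the one remaining ring carbon is deactivated by two carbonyl groups, and K2CO3 is too weak to enolise the ketone; warming is needed because all three hydroxyls are hydrogen-bonded to carbonyls.

Step 4
Reactants: 6 2,4,6-tris(benzyloxy)-3-dodecanoylbenzaldehyde; 7 (triphenylphosphoranylidene)acetaldehyde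
Product: 8 (2E)-3-[2,4,6-tris(benzyloxy)-3-dodecanoylphenyl]prop-2-enal
Conditions: 7 (1.3 equiv), toluene, 90 °C
Reagents that add atoms: none
Why: Wittig olefination with a stabilised ylide, which should give the (E)-enal and leave the hindered ketone alone; the product is a donor-conjugated aldehyde and less electrophilic than 6, which should hold back a second olefination while the ylide is kept near one equivalent.

Step 5
Reactants: 8 (2E)-3-[2,4,6-tris(benzyloxy)-3-dodecanoylphenyl]prop-2-enal; 9 3-(benzyloxy)phenol
Product: 11 (4S)-7-(benzyloxy)-4-[2,4,6-tris(benzyloxy)-3-dodecanoylphenyl]chroman-2-ol (C2 anomers), via hydroxy aldehyde 10 (not isolated)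
Conditions: (R)-α,α-diphenylprolinol trimethylsilyl ether (20 mol%), PhCO2H (20 mol%), toluene, 0 °C to rt
Reagents that add atoms: none
Why: Iminium-catalysed Friedel–Crafts alkylation of an electron-rich phenol followed by hemiacetalisation, a known route from enals to 4-arylchroman-2-ols; C6 of 9 (ortho to OH, para to OBn) adds to the β-carbon of the (E)-iminium ion on the face left open by the diphenyl(silyloxy)methyl group, which for the (R)-catalyst should give the (S) centre that becomes C4; hydrolysis releases 10, whose phenol closes on the aldehyde.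

Step 6
Reactants: 11 (4S)-7-(benzyloxy)-4-[2,4,6-tris(benzyloxy)-3-dodecanoylphenyl]chroman-2-ol; 7 (triphenylphosphoranylidene)acetaldehyde
Product: 12 (2E,5S)-5-[4-(benzyloxy)-2-hydroxyphenyl]-5-[2,4,6-tris(benzyloxy)-3-dodecanoylphenyl]pent-2-enal
Conditions: 7 (1.2 equiv), toluene, 70 °C
Reagents that add atoms: none
Why: Wittig olefination of a lactol, which reacts through the small equilibrium share of its ring-opened hydroxy aldehyde tautomer (the open form 10 already met in step 5); the stabilised ylide should give the (E)-enal, the stereocentre is not involved, and enal 12 reacts with the ylide more slowly than the saturated aldehyde, so single homologation is expected.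

Step 7
Reactants: 12 (2E,5S)-5-[4-(benzyloxy)-2-hydroxyphenyl]-5-[2,4,6-tris(benzyloxy)-3-dodecanoylphenyl]pent-2-enal
Product: 13 {(2R,4S)-7-(benzyloxy)-4-[2,4,6-tris(benzyloxy)-3-dodecanoylphenyl]chroman-2-yl}acetaldehyde
Conditions: (S)-α,α-diphenylprolinol trimethylsilyl ether (20 mol%), PhCO2H (20 mol%), toluene, rt
Reagents that add atoms: none
Why: Amine-catalysed intramolecular oxa-Michael addition of the phenol to the enal iminium ion (6-exo-trig), a known chroman synthesis; the closure is reversible, so C2 should settle trans to C4 (ring D pseudo-axial away from H5, side chain equatorial), and the (S)-catalyst shields the face that would give the cis epimer, so kinetic and thermodynamic preference should both lead to (2R,4S)-13.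

Step 8
Reactants: 13 {(2R,4S)-7-(benzyloxy)-4-[2,4,6-tris(benzyloxy)-3-dodecanoylphenyl]chroman-2-yl}acetaldehyde; 14 methyl vinyl ketone (but-3-en-2-one)
Product: 16 4-{(2R,4S)-7-(benzyloxy)-4-[2,4,6-tris(benzyloxy)-3-dodecanoylphenyl]chroman-2-yl}cyclohex-2-en-1-one (both epimers at the ring carbon C1''), via keto aldehyde 15 (not isolated)
Conditions: 14 (2 equiv), (S)-α,α-diphenylprolinol trimethylsilyl ether (20 mol%), PhCO2H (20 mol%), CH2Cl2, 0 °C; then dibenzylammonium trifluoroacetate (0.5 equiv), toluene, 40 °C
Reagents that add atoms: none
Why: The amine converts aldehyde 13 into an enamine whose α-carbon (C1'') adds to enone 14 in a Michael addition (C1''–C6''), and hydrolysis gives keto aldehyde 15; the ammonium salt then brings the methyl ketone, as its enol or enamine, onto the aldehyde carbon (C2''–C3''), and loss of water gives the conjugated enone 16. The closest known reaction type is the amine-catalysed Michael addition of aldehydes to methyl vinyl ketone followed by aldol cyclodehydration to 4-substituted cyclohex-2-enones, the aldehyde-enamine form of the Robinson annulation. Ring B closes in a 6-(enolendo)-exo-trig aldol mode; closure through the other ketone α-carbon or through the aldehyde α-carbon would need a four-membered ring, so only the cyclohexenone can form. No lasting stereocentre is made: C1'' arises as a mixture of epimers and becomes an aromatic carbon in step 10, and C4 is not touched. The selectivity that matters is bond formation at C1'' against loss of the ring A phenoxide from the enamine, which would open ring C. The buffered, weakly acidic medium at 0 °C keeps the enamine concentration low, enone 14 is an unhindered acceptor used in excess, and the catalyst is the one that closed ring C in step 7, so a ring that opens should return to the same 2,4-trans chroman. The cyclodehydration uses an ammonium salt without added base, which should also prevent deprotonation of 16 at C1'' and the vinylogous expulsion of O1 from C2 that would follow.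

Step 9
Reactants: 16 4-{(2R,4S)-7-(benzyloxy)-4-[2,4,6-tris(benzyloxy)-3-dodecanoylphenyl]chroman-2-yl}cyclohex-2-en-1-one
Product: 17 cross-conjugated trimethylsilyl dienol ether of 16 (4-[(trimethylsilyl)oxy]cyclohexa-2,4-dien-1-yl group on C2)
Conditions: Me3SiCl (3 equiv), then LiN(iPr)2 (1.15 equiv), THF, −78 °C; cold NaHCO3 work-up
Reagents that add atoms: chlorotrimethylsilane, C[Si](C)(C)Cl
Why: Kinetic enolisation with in situ silylation; LiN(iPr)2 removes the unhindered α'-proton at C5'' to give the cross-conjugated dienolate, which is trapped at once, so C1'' is never deprotonated and O1 cannot be expelled from C2; the dodecanoyl ketone, shielded by two ortho benzyloxy groups and a long chain, should react more slowly.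

Step 10
Reactants: 17 cross-conjugated trimethylsilyl dienol ether of 16
Product: 19 1-{2,4,6-tris(benzyloxy)-3-[(2R,4S)-7-(benzyloxy)-2-(4-hydroxyphenyl)chroman-4-yl]phenyl}dodecan-1-one, via cyclohexadienone 18 (not isolated)
Conditions: Pd(OAc)2 (1.1 equiv), MeCN, rt
Reagents that add atoms: none
Why: Saegusa–Ito oxidation; divalent palladium adds to the silyl enol ether at C5'', β-hydride elimination from C6'' gives the cross-conjugated dienone 18, and this keto tautomer of a para-substituted phenol aromatises at once by loss of the C1'' proton, which erases the C1'' centre; the medium contains only acetic acid, so the now benzylic O1–C2 bond should hold.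

Step 11
Reactants: 19 1-{2,4,6-tris(benzyloxy)-3-[(2R,4S)-7-(benzyloxy)-2-(4-hydroxyphenyl)chroman-4-yl]phenyl}dodecan-1-one
Product: 20 1-{2,4,6-trihydroxy-3-[(2R,4S)-7-hydroxy-2-(4-hydroxyphenyl)chroman-4-yl]phenyl}dodecan-1-one (target)
Conditions: H2 (1 atm), 10% Pd/C, EtOAc/MeOH, rt; filtration under argon
Reagents that add atoms: none
Why: Catalytic hydrogenolysis of four aryl benzyl ethers under neutral conditions; O1–C2 is a cyclic secondary alkyl aryl ether that should cleave far more slowly than the primary benzyl ethers, the ketone is held in a hydrogen-bonded chelate once its ortho hydroxyls are free, and no acid or base touches the target, so C2 and C4 should be retained.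

## Compound list

1 | phloroglucinol (benzene-1,3,5-triol) | Oc1cc(O)cc(O)c1 | starting material
2 | dodecanoyl (lauroyl) chloride | CCCCCCCCCCCC(Cl)=O | starting material
3 | 1-(2,4,6-trihydroxyphenyl)dodecan-1-one | CCCCCCCCCCCC(=O)c1c(O)cc(O)cc1O | intermediate
4 | N-[(3-dodecanoyl-2,4,6-trihydroxyphenyl)methylidene]-N-methylmethanaminium chloride | CCCCCCCCCCCC(=O)c1c(O)cc(O)c(C=[N+](C)C)c1O.[Cl-] | intermediate (not isolated)
5 | 3-dodecanoyl-2,4,6-trihydroxybenzaldehyde | CCCCCCCCCCCC(=O)c1c(O)cc(O)c(C=O)c1O | intermediate
6 | 2,4,6-tris(benzyloxy)-3-dodecanoylbenzaldehyde | CCCCCCCCCCCC(=O)c1c(OCc2ccccc2)cc(OCc2ccccc2)c(C=O)c1OCc1ccccc1 | intermediate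
7 | (triphenylphosphoranylidene)acetaldehyde | O=CC=P(c1ccccc1)(c1ccccc1)c1ccccc1 | starting material
8 | (2E)-3-[2,4,6-tris(benzyloxy)-3-dodecanoylphenyl]prop-2-enal | CCCCCCCCCCCC(=O)c1c(OCc2ccccc2)cc(OCc2ccccc2)c(/C=C/C=O)c1OCc1ccccc1 | intermediate
9 | 3-(benzyloxy)phenol | Oc1cccc(OCc2ccccc2)c1 | starting material
10 | (3S)-3-[4-(benzyloxy)-2-hydroxyphenyl]-3-[2,4,6-tris(benzyloxy)-3-dodecanoylphenyl]propanal | CCCCCCCCCCCC(=O)c1c(OCc2ccccc2)cc(OCc2ccccc2)c([C@@H](CC=O)c2ccc(OCc3ccccc3)cc2O)c1OCc1ccccc1 | intermediate (not isolated)
11 | 1-{2,4,6-tris(benzyloxy)-3-[(4S)-7-(benzyloxy)-2-hydroxy-3,4-dihydro-2H-chromen-4-yl]phenyl}dodecan-1-one (C2 anomers) | CCCCCCCCCCCC(=O)c1c(OCc2ccccc2)cc(OCc2ccccc2)c([C@H]2CC(O)Oc3cc(OCc4ccccc4)ccc32)c1OCc1ccccc1 | intermediate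
12 | (2E,5S)-5-[4-(benzyloxy)-2-hydroxyphenyl]-5-[2,4,6-tris(benzyloxy)-3-dodecanoylphenyl]pent-2-enal | CCCCCCCCCCCC(=O)c1c(OCc2ccccc2)cc(OCc2ccccc2)c([C@@H](C/C=C/C=O)c2ccc(OCc3ccccc3)cc2O)c1OCc1ccccc1 | intermediate
13 | {(2R,4S)-7-(benzyloxy)-4-[2,4,6-tris(benzyloxy)-3-dodecanoylphenyl]-3,4-dihydro-2H-chromen-2-yl}acetaldehyde | CCCCCCCCCCCC(=O)c1c(OCc4ccccc4)cc(OCc4ccccc4)c([C@H]2C[C@H](CC=O)Oc3cc(OCc4ccccc4)ccc32)c1OCc1ccccc1 | intermediate (key-step precursor)
14 | methyl vinyl ketone (but-3-en-2-one) | CC(=O)C=C | starting material
15 | 2-{(2R,4S)-7-(benzyloxy)-4-[2,4,6-tris(benzyloxy)-3-dodecanoylphenyl]-3,4-dihydro-2H-chromen-2-yl}-5-oxohexanal (epimers at C2 of the hexanal) | CCCCCCCCCCCC(=O)c1c(OCc4ccccc4)cc(OCc4ccccc4)c([C@H]2C[C@H](C(C=O)CCC(C)=O)Oc3cc(OCc4ccccc4)ccc32)c1OCc1ccccc1 | intermediate (not isolated)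
16 | 4-{(2R,4S)-7-(benzyloxy)-4-[2,4,6-tris(benzyloxy)-3-dodecanoylphenyl]-3,4-dihydro-2H-chromen-2-yl}cyclohex-2-en-1-one (epimers at C4 of the enone) | CCCCCCCCCCCC(=O)c1c(OCc4ccccc4)cc(OCc4ccccc4)c([C@H]2C[C@H](C3C=CC(=O)CC3)Oc3cc(OCc4ccccc4)ccc32)c1OCc1ccccc1 | intermediate (key-step product)
17 | 1-{2,4,6-tris(benzyloxy)-3-[(2R,4S)-7-(benzyloxy)-2-{4-[(trimethylsilyl)oxy]cyclohexa-2,4-dien-1-yl}-3,4-dihydro-2H-chromen-4-yl]phenyl}dodecan-1-one (epimers at the ring carbon bound to C2) | CCCCCCCCCCCC(=O)c1c(OCc4ccccc4)cc(OCc4ccccc4)c([C@H]2C[C@H](C3C=CC(O[Si](C)(C)C)=CC3)Oc3cc(OCc4ccccc4)ccc32)c1OCc1ccccc1 | intermediate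
18 | 4-{(2R,4S)-7-(benzyloxy)-4-[2,4,6-tris(benzyloxy)-3-dodecanoylphenyl]-3,4-dihydro-2H-chromen-2-yl}cyclohexa-2,5-dien-1-one | CCCCCCCCCCCC(=O)c1c(OCc4ccccc4)cc(OCc4ccccc4)c([C@H]2C[C@H](C3C=CC(=O)C=C3)Oc3cc(OCc4ccccc4)ccc32)c1OCc1ccccc1 | intermediate (not isolated)
19 | 1-{2,4,6-tris(benzyloxy)-3-[(2R,4S)-7-(benzyloxy)-2-(4-hydroxyphenyl)-3,4-dihydro-2H-chromen-4-yl]phenyl}dodecan-1-one | CCCCCCCCCCCC(=O)c1c(OCc4ccccc4)cc(OCc4ccccc4)c([C@H]2C[C@H](c3ccc(O)cc3)Oc3cc(OCc4ccccc4)ccc32)c1OCc1ccccc1 | intermediate
20 | 1-{2,4,6-trihydroxy-3-[(2R,4S)-7-hydroxy-2-(4-hydroxyphenyl)-3,4-dihydro-2H-chromen-4-yl]phenyl}dodecan-1-one (CNP0293819.3) | CCCCCCCCCCCC(=O)c1c(O)cc(O)c([C@H]2C[C@H](c3ccc(O)cc3)Oc3cc(O)ccc32)c1O | target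

## Step count and least certain steps

Total: 11 steps. Longest linear sequence: 11 steps (1 to 20); compounds 2, 7, 9 and 14 enter as purchased materials.

**Step 8 (key step).** The most likely failure is loss of the ring A phenoxide from the enamine of 13 (opening of ring C) faster than addition to 14, followed by side reactions of the opened enal. A second possibility is deprotonation of 16 at C1'' with vinylogous loss of O1. Fallback, from 13 back to 16, with no amine present during carbon–carbon bond formation: 13 is converted with Me3SiOTf (1.1 equiv)/Et3N (CH2Cl2, −20 °C), under which the unhindered aldehyde should be silylated ahead of the shielded dodecanoyl ketone, into its silyl enol ether, 1-{2,4,6-tris(benzyloxy)-3-[(2R,4S)-7-(benzyloxy)-2-{2-[(trimethylsilyl)oxy]ethenyl}-3,4-dihydro-2H-chromen-4-yl]phenyl}dodecan-1-one F5. A Mukaiyama–Michael addition of F5 to 14 (BF3·OEt2, CH2Cl2, −78 °C) gives keto aldehyde 15 after aqueous work-up. Compound 15 is cyclised with dibenzylammonium trifluoroacetate as in the second stage of step 8, rejoining the route at 16.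

**Step 5.** The iminium ion of 8 is hindered and donor-stabilised and 9 is only a moderate nucleophile, so the Friedel–Crafts addition may be slow. Attack through the position para to the hydroxyl would give an adduct that cannot close to the lactol, and a sluggish catalysed path lowers enantioselectivity. Fallback, from 8 and 9 back to 12, replacing asymmetric catalysis by resolution: a small achiral ammonium catalyst (morpholinium trifluoroacetate, toluene, 60 °C) allows forcing conditions and gives the racemic lactol, 1-{2,4,6-tris(benzyloxy)-3-[7-(benzyloxy)-2-hydroxy-3,4-dihydro-2H-chromen-4-yl]phenyl}dodecan-1-one F1. Wittig reaction with 7 as in step 6 gives the racemic enal, (2E)-5-[4-(benzyloxy)-2-hydroxyphenyl]-5-[2,4,6-tris(benzyloxy)-3-dodecanoylphenyl]pent-2-enal F2, which has a single stereocentre. Preparative chromatography on a chiral stationary phase separates the enantiomers, and the (5S) enantiomer is 12.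

**Step 7.** The equilibrium between the C2 epimers may not favour the trans chroman strongly enough, giving incomplete diastereoselection in ring closure. Fallback, from 11 back to 13, closing O1–C2 by stereospecific substitution instead of conjugate addition: the ring-opened aldehyde form of 11 is allylated with (+)-B-allyldiisopinocampheylborane (the reagent from (−)-α-pinene; 2.2 equiv, Et2O, −78 °C; then aq. NaOH/H2O2), which by its usual facial preference should give 1-{2,4,6-tris(benzyloxy)-3-[(1S,3R)-1-[4-(benzyloxy)-2-hydroxyphenyl]-3-hydroxyhex-5-en-1-yl]phenyl}dodecan-1-one F3. Mitsunobu etherification (PPh3, diisopropyl azodicarboxylate, THF, 0 °C) joins the phenol oxygen to the carbinol carbon with inversion and gives the trans 2-allyl chroman, 1-{2,4,6-tris(benzyloxy)-3-[(2S,4S)-7-(benzyloxy)-2-(prop-2-en-1-yl)-3,4-dihydro-2H-chromen-4-yl]phenyl}dodecan-1-one F4. Its descriptor at C2 differs from that of 13 only through the priority change of the side chain. Lemieux–Johnson cleavage of the terminal alkene (K2OsO4·2H2O cat., NaIO4, 2,6-lutidine, dioxane/H2O) gives 13.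

**Step 9.** Enolisation may not discriminate between the ring B enone and the dodecanoyl ketone, leaving part of the enone unsilylated and, in step 10, dehydrogenating part of the side chain. Fallback, from 16 to 20, accepting reaction at both ketones and correcting it in the final reduction: excess LiN(iPr)2/Me3SiCl (2.5 equiv each, THF, −78 °C) gives the bis(silyl enol ether), (2R,4S)-7-(benzyloxy)-4-{2,4,6-tris(benzyloxy)-3-[1-(trimethylsilyloxy)dodec-1-en-1-yl]phenyl}-2-{4-[(trimethylsilyl)oxy]cyclohexa-2,4-dien-1-yl}chroman F6. Pd(OAc)2 (2.2 equiv, MeCN, rt) dehydrogenates both positions to (2E)-1-{2,4,6-tris(benzyloxy)-3-[(2R,4S)-7-(benzyloxy)-2-(4-hydroxyphenyl)-3,4-dihydro-2H-chromen-4-yl]phenyl}dodec-2-en-1-one F7. Hydrogenation under the conditions of step 11 saturates the side-chain alkene before and while the benzyl ethers are removed, giving 20.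

**Step 3.** Benzylation may be incomplete on the three chelated hydroxyls, and the phenoxide may be alkylated on its remaining ring carbon. Fallback, from 5 to 6, alkylating through an activated alcohol instead of a free phenoxide and a halide: Mitsunobu etherification with benzyl alcohol (PPh3, diisopropyl azodicarboxylate, THF, 0 °C to rt), which is selective for oxygen and well suited to acidic phenols. This fallback makes no new compound (F0).

## Further compounds

F0 | step 3 | none | none
F1 | step 5 | racemic 1-{2,4,6-tris(benzyloxy)-3-[7-(benzyloxy)-2-hydroxy-3,4-dihydro-2H-chromen-4-yl]phenyl}dodecan-1-one | CCCCCCCCCCCC(=O)c1c(OCc2ccccc2)cc(OCc2ccccc2)c(C2CC(O)Oc3cc(OCc4ccccc4)ccc32)c1OCc1ccccc1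
F2 | step 5 | racemic (2E)-5-[4-(benzyloxy)-2-hydroxyphenyl]-5-[2,4,6-tris(benzyloxy)-3-dodecanoylphenyl]pent-2-enal | CCCCCCCCCCCC(=O)c1c(OCc2ccccc2)cc(OCc2ccccc2)c(C(C/C=C/C=O)c2ccc(OCc3ccccc3)cc2O)c1OCc1ccccc1
F3 | step 7 | 1-{2,4,6-tris(benzyloxy)-3-[(1S,3R)-1-[4-(benzyloxy)-2-hydroxyphenyl]-3-hydroxyhex-5-en-1-yl]phenyl}dodecan-1-one | CCCCCCCCCCCC(=O)c1c(OCc2ccccc2)cc(OCc2ccccc2)c([C@@H](C[C@H](O)CC=C)c2ccc(OCc3ccccc3)cc2O)c1OCc1ccccc1
F4 | step 7 | 1-{2,4,6-tris(benzyloxy)-3-[(2S,4S)-7-(benzyloxy)-2-(prop-2-en-1-yl)-3,4-dihydro-2H-chromen-4-yl]phenyl}dodecan-1-one | CCCCCCCCCCCC(=O)c1c(OCc4ccccc4)cc(OCc4ccccc4)c([C@H]2C[C@H](CC=C)Oc3cc(OCc4ccccc4)ccc32)c1OCc1ccccc1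
F5 | step 8 | 1-{2,4,6-tris(benzyloxy)-3-[(2R,4S)-7-(benzyloxy)-2-{2-[(trimethylsilyl)oxy]ethenyl}-3,4-dihydro-2H-chromen-4-yl]phenyl}dodecan-1-one (E/Z mixture) | CCCCCCCCCCCC(=O)c1c(OCc4ccccc4)cc(OCc4ccccc4)c([C@H]2C[C@H](C=CO[Si](C)(C)C)Oc3cc(OCc4ccccc4)ccc32)c1OCc1ccccc1
F6 | step 9 | (2R,4S)-7-(benzyloxy)-4-{2,4,6-tris(benzyloxy)-3-[1-(trimethylsilyloxy)dodec-1-en-1-yl]phenyl}-2-{4-[(trimethylsilyl)oxy]cyclohexa-2,4-dien-1-yl}chroman | CCCCCCCCCCC=C(O[Si](C)(C)C)c1c(OCc4ccccc4)cc(OCc4ccccc4)c([C@H]2C[C@H](C3C=CC(O[Si](C)(C)C)=CC3)Oc3cc(OCc4ccccc4)ccc32)c1OCc1ccccc1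
F7 | step 9 | (2E)-1-{2,4,6-tris(benzyloxy)-3-[(2R,4S)-7-(benzyloxy)-2-(4-hydroxyphenyl)-3,4-dihydro-2H-chromen-4-yl]phenyl}dodec-2-en-1-one | CCCCCCCCC/C=C/C(=O)c1c(OCc4ccccc4)cc(OCc4ccccc4)c([C@H]2C[C@H](c3ccc(O)cc3)Oc3cc(OCc4ccccc4)ccc32)c1OCc1ccccc1
A1 | alternative 1 | tri(propan-2-yl)({[(2R,4R)-7-(benzyloxy)-2-[4-(benzyloxy)phenyl]-3,4-dihydro-2H-chromen-4-yl]ethynyl}oxy)silane | CC(C)[Si](C(C)C)(C(C)C)OC#C[C@H]2C[C@H](c3ccc(OCc4ccccc4)cc3)Oc3cc(OCc4ccccc4)ccc32
A2 | alternative 1 | 3-(benzyloxy)cyclobut-2-en-1-one | O=C1C=C(OCc2ccccc2)C1
A3 | alternative 1 | 5-(benzyloxy)-2-{(2R,4S)-7-(benzyloxy)-2-[4-(benzyloxy)phenyl]-3,4-dihydro-2H-chromen-4-yl}-3-{[tri(propan-2-yl)silyl]oxy}phenol | Oc1cc(OCc5ccccc5)cc(O[Si](C(C)C)(C(C)C)C(C)C)c1[C@H]2C[C@H](c3ccc(OCc4ccccc4)cc3)Oc3cc(OCc4ccccc4)ccc32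
A4 | alternative 2 | dimethyl 2-{(1S,3R)-3-[4-(benzyloxy)phenyl]-3-[(tert-butyldimethylsilyl)oxy]-1-[2,4,6-tris(benzyloxy)-3-dodecanoylphenyl]propyl}propanedioate | CCCCCCCCCCCC(=O)c1c(OCc4ccccc4)cc(OCc4ccccc4)c([C@@H](C[C@H](c3ccc(OCc4ccccc4)cc3)O[Si](C)(C)C(C)(C)C)C(C(=O)OC)C(=O)OC)c1OCc1ccccc1
A5 | alternative 2 | methyl 1-{(1R,3R)-3-[4-(benzyloxy)phenyl]-3-[(tert-butyldimethylsilyl)oxy]-1-[2,4,6-tris(benzyloxy)-3-dodecanoylphenyl]propyl}-2,4-dioxocyclohexane-1-carboxylate (epimers at ring C1) | CCCCCCCCCCCC(=O)c1c(OCc4ccccc4)cc(OCc4ccccc4)c([C@@H](C[C@H](c3ccc(OCc4ccccc4)cc3)O[Si](C)(C)C(C)(C)C)C3(C(=O)OC)CCC(=O)CC3=O)c1OCc1ccccc1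
A6 | alternative 3 | (1R,2R)-1-[4-(benzyloxy)phenyl]-2-[2,4,6-tris(benzyloxy)-3-bromophenyl]cyclopropane | Brc1c(OCc5ccccc5)cc(OCc5ccccc5)c([C@@H]2C[C@H]2c3ccc(OCc4ccccc4)cc3)c1OCc1ccccc1
A7 | alternative 3 | (2R,4S)-7-(benzyloxy)-2-[4-(benzyloxy)phenyl]-4-[2,4,6-tris(benzyloxy)-3-bromophenyl]-3,4-dihydro-2H-chromene | Brc1c(OCc4ccccc4)cc(OCc4ccccc4)c([C@H]2C[C@H](c3ccc(OCc4ccccc4)cc3)Oc3cc(OCc4ccccc4)ccc32)c1OCc1ccccc1
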